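**Plan**

- Labels: indenone C1 (C=O), C2, C3, C3a, C4 (OH), C6 (OMe), C7a; ring B = aryl on C2, ring C = orcinol ring on C3, ring D = benzoate ring.
- Cuts: C1–C7a (five-membered ring) first. C1 is then re-joined to O4, which sits peri to C3, as a six-membered lactone, so the core becomes an isomeric 3,4-diaryl-7-methoxycoumarin. Further cuts: C3–ring C, C2–ring B, and the ring B–O–ring D ether bond.
- Enabling feature: in the opened lactone the amide carbon C1 lies cis to the benzo-ring aryl, whose only free ortho position is C7a–H (the other carries O4; ring C has no ortho hydrogen). C7a is meta to O4 and O6 and so closed to acylium chemistry; the bond is therefore made with C7a as a carbanion.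
- Forward: ring D bromide + ring B phenol (Ullmann ether), Dakin oxidation, MOM, boronate; coumarin C3 arylation through its iodonium ylide, C4 triflate, Negishi coupling with ring C; lactone opening with LiNEt2 and capping of O4; remote metalation closes C1–C7a; global MOM removal.
- Stereochemistry: the target has no stereocentre. The one geometric element on the way, amide cis to the benzo-ring aryl across C2=C3, is inherited from the lactone ring.

Key step: step 13

Assumption: rotation about the aryl–indenone and diaryl ether bonds of the target is taken as fast at room temperature, so no atropisomer has to be controlled.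

**Route**

Step 1
Reactants: 1 3-bromo-5-methylphenol
Product: 2 1-bromo-3-(methoxymethoxy)-5-methylbenzene
Conditions: NaH, MOMCl, DMF, 0 °C → rt
Reagents that add atoms: chloromethyl methyl ether (MOMCl), COCCl
Why: O-alkylation of the phenoxide (Williamson type) should give the MOM ether, which also serves as the ortho-directing group for step 2.

Step 2
Reactants: 2 1-bromo-3-(methoxymethoxy)-5-methylbenzene
Product: 4 methyl 2-bromo-6-(methoxymethoxy)-4-methylbenzoate, via aryllithium 3 (not isolated)
Conditions: LiN(i-Pr)2, THF, −78 °C; then ClCO2Me, −78 °C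
Reagents that add atoms: methyl chloroformate, COC(=O)Cl
Why: Directed ortho-metalation: the hydrogen between Br and OMOM is the most acidic, the amide base at −78 °C should remove it without bromine–lithium exchange or aryne formation, and the aryllithium is acylated by the chloroformate.

Step 3
Reactants: 4 methyl 2-bromo-6-(methoxymethoxy)-4-methylbenzoate; 5 3-bromo-2-hydroxy-5-methoxybenzaldehyde
Product: 6 methyl 2-(2-bromo-6-formyl-4-methoxyphenoxy)-6-(methoxymethoxy)-4-methylbenzoate
Conditions: CuI (10 mol%), picolinic acid (20 mol%), K3PO4, DMSO, 90 °C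
Reagents that add atoms: none
Why: Ullmann diaryl ether synthesis: the bromide of 4 is activated by its ortho ester, whereas the bromide of 5 sits on an electron-rich phenoxide ring and should stay untouched.

Step 4
Reactants: 6 methyl 2-(2-bromo-6-formyl-4-methoxyphenoxy)-6-(methoxymethoxy)-4-methylbenzoate
Product: 8 methyl 2-(2-bromo-6-hydroxy-4-methoxyphenoxy)-6-(methoxymethoxy)-4-methylbenzoate, via aryl formate 7 (not isolated)
Conditions: mCPBA, CH2Cl2, rt; then K2CO3 (cat.), MeOH, 0 °C
Reagents that add atoms: 3-chloroperbenzoic acid (mCPBA), OOC(=O)c1cccc(Cl)c1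
Why: Dakin-type Baeyer–Villiger oxidation: the aryl group with the ortho aryloxy donor should migrate in preference to hydride, and mild methanolysis of the formate frees the phenol without touching the hindered benzoate.

Step 5
Reactants: 8 methyl 2-(2-bromo-6-hydroxy-4-methoxyphenoxy)-6-(methoxymethoxy)-4-methylbenzoate
Product: 9 methyl 2-[2-bromo-4-methoxy-6-(methoxymethoxy)phenoxy]-6-(methoxymethoxy)-4-methylbenzoate
Conditions: NaH, MOMCl, DMF, 0 °C → rt
Reagents that add atoms: chloromethyl methyl ether (MOMCl), COCCl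
Why: O-alkylation of the phenoxide gives the second MOM ether, so that all phenols destined to be free in the target carry the same acid-labile group.

Step 6
Reactants: 9 methyl 2-[2-bromo-4-methoxy-6-(methoxymethoxy)phenoxy]-6-(methoxymethoxy)-4-methylbenzoate
Product: 10 methyl 2-[4-methoxy-2-(methoxymethoxy)-6-(4,4,5,5-tetramethyl-1,3,2-dioxaborolan-2-yl)phenoxy]-6-(methoxymethoxy)-4-methylbenzoate
Conditions: B2pin2, PdCl2(dppf) (5 mol%), KOAc, 1,4-dioxane, 90 °C
Reagents that add atoms: bis(pinacolato)diboron (B2pin2), CC1(C)OB(B2OC(C)(C)C(C)(C)O2)OC1(C)C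
Why: Miyaura borylation of the aryl bromide; the weak acetate base should not trigger Suzuki homocoupling and the ester and MOM ethers are inert.

Step 7
Reactants: 11 4-hydroxy-7-methoxy-2H-chromen-2-one
Product: 12 7-methoxy-2-oxo-3-(phenyliodonio)-2H-chromen-4-olate (iodonium ylide)
Conditions: PhI(OAc)2, Na2CO3, H2O, rt
Reagents that add atoms: (diacetoxyiodo)benzene, CC(=O)OI(OC(C)=O)c1ccccc1
Why: The 1,3-dicarbonyl-type C3–H of a 4-hydroxycoumarin condenses with the trivalent iodine reagent to a stable iodonium ylide, which makes C3 an electrophile for cross-coupling.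

Step 8
Reactants: 12 7-methoxy-2-oxo-3-(phenyliodonio)-2H-chromen-4-olate; 10 methyl 2-[4-methoxy-2-(methoxymethoxy)-6-(4,4,5,5-tetramethyl-1,3,2-dioxaborolan-2-yl)phenoxy]-6-(methoxymethoxy)-4-methylbenzoate
Product: 13 methyl 2-[2-(4-hydroxy-7-methoxy-2-oxo-2H-chromen-3-yl)-4-methoxy-6-(methoxymethoxy)phenoxy]-6-(methoxymethoxy)-4-methylbenzoate
Conditions: Pd(P(t-Bu)3)2 (5 mol%), LiOH·H2O, DME/H2O, rt; aq. HCl work-up
Reagents that add atoms: none
Why: Suzuki–Miyaura-type coupling in which the iodonium ylide is the electrophile (insertion of palladium at C3–I with loss of iodobenzene, transmetalation from the boronate, reductive elimination), a known route to 3-aryl-4-hydroxycoumarins that leaves the doubly ortho-substituted benzoate intact.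

Step 9
Reactants: 13 methyl 2-[2-(4-hydroxy-7-methoxy-2-oxo-2H-chromen-3-yl)-4-methoxy-6-(methoxymethoxy)phenoxy]-6-(methoxymethoxy)-4-methylbenzoate
Product: 14 methyl 2-[4-methoxy-2-(methoxymethoxy)-6-(7-methoxy-2-oxo-4-{[(trifluoromethyl)sulfonyl]oxy}-2H-chromen-3-yl)phenoxy]-6-(methoxymethoxy)-4-methylbenzoate
Conditions: Tf2O, Et3N, CH2Cl2, −78 → 0 °C
Reagents that add atoms: trifluoromethanesulfonic anhydride (Tf2O), O=S(=O)(OS(=O)(=O)C(F)(F)F)C(F)(F)F
Why: O-sulfonylation of the acidic enol gives the vinylogous acyl triflate, the standard C4 electrophile of the coumarin series.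

Step 10
Reactants: 15 orcinol (5-methylbenzene-1,3-diol)
Product: 16 1,3-bis(methoxymethoxy)-5-methylbenzene
Conditions: NaH, MOMCl, DMF, 0 °C → rt
Reagents that add atoms: chloromethyl methyl ether (MOMCl), COCCl
Why: Double O-alkylation of the bis-phenoxide gives the bis-MOM ether, whose two acetal groups direct the metalation in step 11.

Step 11
Reactants: 16 1,3-bis(methoxymethoxy)-5-methylbenzene; 14 methyl 2-[4-methoxy-2-(methoxymethoxy)-6-(7-methoxy-2-oxo-4-{[(trifluoromethyl)sulfonyl]oxy}-2H-chromen-3-yl)phenoxy]-6-(methoxymethoxy)-4-methylbenzoate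
Product: 19 methyl 2-[2-{4-[2,6-bis(methoxymethoxy)-4-methylphenyl]-7-methoxy-2-oxo-2H-chromen-3-yl}-4-methoxy-6-(methoxymethoxy)phenoxy]-6-(methoxymethoxy)-4-methylbenzoate, via aryllithium 17 (not isolated), via arylzinc chloride 18 (not isolated)
Conditions: 16, n-BuLi, THF, 0 °C; ZnCl2, 0 °C → rt; then 14, Pd2(dba)3 (2.5 mol%), SPhos (10 mol%), THF, 60 °C
Reagents that add atoms: none
Why: Directed ortho-metalation between the two OMOM groups, transmetalation to zinc and Negishi coupling; the C4 triflate adds readily to zerovalent palladium, the biarylphosphine ligand is known to couple doubly ortho-substituted arylzincs, and ester and lactone are inert to the arylzinc.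

Step 12
Reactants: 19 methyl 2-[2-{4-[2,6-bis(methoxymethoxy)-4-methylphenyl]-7-methoxy-2-oxo-2H-chromen-3-yl}-4-methoxy-6-(methoxymethoxy)phenoxy]-6-(methoxymethoxy)-4-methylbenzoate
Product: 21 methyl 2-[2-{(E)-2-[2,6-bis(methoxymethoxy)-4-methylphenyl]-1-(diethylcarbamoyl)-2-[4-methoxy-2-(methoxymethoxy)phenyl]ethenyl}-4-methoxy-6-(methoxymethoxy)phenoxy]-6-(methoxymethoxy)-4-methylbenzoate (carboxamide cis to the 4-methoxy-2-(methoxymethoxy)phenyl ring), via lithium phenoxide 20 (not isolated)
Conditions: LiNEt2, THF, −78 → −20 °C; then MOMCl, −20 °C → rt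
Reagents that add atoms: lithium diethylamide, CCN([Li])CC; chloromethyl methyl ether (MOMCl), COCCl
Why: Aminolysis of the lactone (an aryl ester): the tetrahedral intermediate expels the phenoxide, which is capped in situ so that neither re-lactonization nor rotation about C2=C3 through its quinone-methide resonance form can occur; the amide therefore stays cis to the benzo-ring aryl, and the ring D ester is shielded by its two ortho substituents.

Step 13
Reactants: 21 methyl 2-[2-{(E)-2-[2,6-bis(methoxymethoxy)-4-methylphenyl]-1-(diethylcarbamoyl)-2-[4-methoxy-2-(methoxymethoxy)phenyl]ethenyl}-4-methoxy-6-(methoxymethoxy)phenoxy]-6-(methoxymethoxy)-4-methylbenzoate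
Product: 24 methyl 2-[2-{3-[2,6-bis(methoxymethoxy)-4-methylphenyl]-6-methoxy-4-(methoxymethoxy)-1-oxo-1H-inden-2-yl}-4-methoxy-6-(methoxymethoxy)phenoxy]-6-(methoxymethoxy)-4-methylbenzoate (pentakis-MOM ether of ascomindone B), via C7a-aryllithium 22 (not isolated), via lithium aminal alkoxide 23 (not isolated)
Conditions: LiN(i-Pr)2 (3 equiv), THF, −78 → 0 °C; then H2O
Reagents that add atoms: none
Why: Proposed new method: lithium diisopropylamide is expected to bind the amide oxygen and remove C7a–H, the only hydrogen held next to it (ring C has both ortho positions oxygenated, ring B could only close a four-membered ring), and aryllithium 22 then adds to the amide carbon C1 to give aminal alkoxide 23, which loses diethylamine on work-up. The closest known reaction type is the directed remote metalation–cyclization of N,N-diethyl biaryl-2-carboxamides to fluorenones; the C2=C3 double bond here takes the place of the second aryl ring and holds C1 and C7a–H at the same distance. The five-membered ring closes in the 5-exo-trig mode, the aryl carbanion attacking a carbonyl whose C=O bond lies outside the new ring. No stereocentre is formed; the cis geometry needed for closure was fixed by the lactone and carried through step 12. The step needs site selectivity for C7a over the hydrogens flanked by OMOM and OMe groups and chemoselectivity for the amide over the ring D ester: lithiation elsewhere is reversible and has no electrophile within reach, whereas closure at C1 is irreversible, and the ester is shielded by two ortho substituents and twisted out of conjugation. Because C7a reacts as a nucleophile, its position meta to both ring oxygens, which would disfavour a Friedel–Crafts closure, does not matter.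

Step 14
Reactants: 24 methyl 2-[2-{3-[2,6-bis(methoxymethoxy)-4-methylphenyl]-6-methoxy-4-(methoxymethoxy)-1-oxo-1H-inden-2-yl}-4-methoxy-6-(methoxymethoxy)phenoxy]-6-(methoxymethoxy)-4-methylbenzoate
Product: 25 ascomindone B, methyl 2-{2-[3-(2,6-dihydroxy-4-methylphenyl)-4-hydroxy-6-methoxy-1-oxo-1H-inden-2-yl]-6-hydroxy-4-methoxyphenoxy}-6-hydroxy-4-methylbenzoate
Conditions: HCl (3 M in MeOH), 45 °C
Reagents that add atoms: none
Why: Acid-catalysed acetal cleavage should remove all five MOM ethers at once, while the methyl ethers, the methyl ester, the diaryl ether and the indenone are stable to these conditions.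

**Compound list**

1 | 3-bromo-5-methylphenol | Cc1cc(O)cc(Br)c1 | starting material
2 | 1-bromo-3-(methoxymethoxy)-5-methylbenzene | COCOc1cc(C)cc(Br)c1 | intermediate
3 | [2-bromo-6-(methoxymethoxy)-4-methylphenyl]lithium | [Li]c1c(Br)cc(C)cc1OCOC | intermediate (not isolated)
4 | methyl 2-bromo-6-(methoxymethoxy)-4-methylbenzoate | COC(=O)c1c(Br)cc(C)cc1OCOC | intermediate
5 | 3-bromo-2-hydroxy-5-methoxybenzaldehyde | COc1cc(Br)c(O)c(C=O)c1 | starting material
6 | methyl 2-(2-bromo-6-formyl-4-methoxyphenoxy)-6-(methoxymethoxy)-4-methylbenzoate | COC(=O)c1c(OCOC)cc(C)cc1Oc1c(Br)cc(OC)cc1C=O | intermediate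
7 | methyl 2-[2-bromo-6-(formyloxy)-4-methoxyphenoxy]-6-(methoxymethoxy)-4-methylbenzoate | COC(=O)c1c(OCOC)cc(C)cc1Oc1c(Br)cc(OC)cc1OC=O | intermediate (not isolated)
8 | methyl 2-(2-bromo-6-hydroxy-4-methoxyphenoxy)-6-(methoxymethoxy)-4-methylbenzoate | COC(=O)c1c(OCOC)cc(C)cc1Oc1c(Br)cc(OC)cc1O | intermediate
9 | methyl 2-[2-bromo-4-methoxy-6-(methoxymethoxy)phenoxy]-6-(methoxymethoxy)-4-methylbenzoate | COC(=O)c1c(OCOC)cc(C)cc1Oc1c(Br)cc(OC)cc1OCOC | intermediate
10 | methyl 2-[4-methoxy-2-(methoxymethoxy)-6-(4,4,5,5-tetramethyl-1,3,2-dioxaborolan-2-yl)phenoxy]-6-(methoxymethoxy)-4-methylbenzoate | COC(=O)c1c(OCOC)cc(C)cc1Oc1c(B2OC(C)(C)C(C)(C)O2)cc(OC)cc1OCOC | intermediate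
11 | 4-hydroxy-7-methoxy-2H-chromen-2-one | COc1ccc2c(O)cc(=O)oc2c1 | starting material
12 | 7-methoxy-2-oxo-3-(phenyliodonio)-2H-chromen-4-olate | COc1ccc2c([O-])c([I+]c3ccccc3)c(=O)oc2c1 | intermediate
13 | methyl 2-[2-(4-hydroxy-7-methoxy-2-oxo-2H-chromen-3-yl)-4-methoxy-6-(methoxymethoxy)phenoxy]-6-(methoxymethoxy)-4-methylbenzoate | COC(=O)c1c(OCOC)cc(C)cc1Oc1c(OCOC)cc(OC)cc1-c1c(O)c2ccc(OC)cc2oc1=O | intermediate
14 | methyl 2-[4-methoxy-2-(methoxymethoxy)-6-(7-methoxy-2-oxo-4-{[(trifluoromethyl)sulfonyl]oxy}-2H-chromen-3-yl)phenoxy]-6-(methoxymethoxy)-4-methylbenzoate | COC(=O)c1c(OCOC)cc(C)cc1Oc1c(OCOC)cc(OC)cc1-c1c(OS(=O)(=O)C(F)(F)F)c2ccc(OC)cc2oc1=O | intermediate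
15 | orcinol (5-methylbenzene-1,3-diol) | Cc1cc(O)cc(O)c1 | starting material
16 | 1,3-bis(methoxymethoxy)-5-methylbenzene | COCOc1cc(C)cc(OCOC)c1 | intermediate
17 | [2,6-bis(methoxymethoxy)-4-methylphenyl]lithium | [Li]c1c(OCOC)cc(C)cc1OCOC | intermediate (not isolated)
18 | [2,6-bis(methoxymethoxy)-4-methylphenyl]zinc chloride | Cl[Zn]c1c(OCOC)cc(C)cc1OCOC | intermediate (not isolated)
19 | methyl 2-[2-{4-[2,6-bis(methoxymethoxy)-4-methylphenyl]-7-methoxy-2-oxo-2H-chromen-3-yl}-4-methoxy-6-(methoxymethoxy)phenoxy]-6-(methoxymethoxy)-4-methylbenzoate | COC(=O)c1c(OCOC)cc(C)cc1Oc1c(OCOC)cc(OC)cc1-c1c(-c2c(OCOC)cc(C)cc2OCOC)c2ccc(OC)cc2oc1=O | intermediate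
20 | lithium phenoxide of the ring-opened (E)-N,N-diethylacrylamide (amide cis to the lithium 2-oxido-4-methoxyphenyl ring) | CCN(CC)C(=O)/C(c1cc(OC)cc(OCOC)c1Oc1cc(C)cc(OCOC)c1C(=O)OC)=C(/c1c(OCOC)cc(C)cc1OCOC)c1ccc(OC)cc1O[Li] | intermediate (not isolated)
21 | methyl 2-[2-{(E)-2-[2,6-bis(methoxymethoxy)-4-methylphenyl]-1-(diethylcarbamoyl)-2-[4-methoxy-2-(methoxymethoxy)phenyl]ethenyl}-4-methoxy-6-(methoxymethoxy)phenoxy]-6-(methoxymethoxy)-4-methylbenzoate | CCN(CC)C(=O)/C(c1cc(OC)cc(OCOC)c1Oc1cc(C)cc(OCOC)c1C(=O)OC)=C(/c1c(OCOC)cc(C)cc1OCOC)c1ccc(OC)cc1OCOC | intermediate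
22 | C7a-lithiated derivative of 21 (lithium on the ring carbon ortho to the alkene and para to C5) | CCN(CC)C(=O)/C(c1cc(OC)cc(OCOC)c1Oc1cc(C)cc(OCOC)c1C(=O)OC)=C(/c1c(OCOC)cc(C)cc1OCOC)c1c([Li])cc(OC)cc1OCOC | intermediate (not isolated)
23 | lithium 1-(diethylamino)-1H-inden-1-olate adduct (racemic at C1), precursor of 24 | COC(=O)c1c(OCOC)cc(C)cc1Oc1c(OCOC)cc(OC)cc1C1=C(c2c(OCOC)cc(C)cc2OCOC)c2c(OCOC)cc(OC)cc2C1(O[Li])N(CC)CC | intermediate (not isolated)
24 | methyl 2-[2-{3-[2,6-bis(methoxymethoxy)-4-methylphenyl]-6-methoxy-4-(methoxymethoxy)-1-oxo-1H-inden-2-yl}-4-methoxy-6-(methoxymethoxy)phenoxy]-6-(methoxymethoxy)-4-methylbenzoate | COC(=O)c1c(OCOC)cc(C)cc1Oc1c(OCOC)cc(OC)cc1C1=C(c2c(OCOC)cc(C)cc2OCOC)c2c(OCOC)cc(OC)cc2C1=O | intermediate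
25 | ascomindone B | COC(=O)c1c(O)cc(C)cc1Oc1c(O)cc(OC)cc1C1=C(c2c(O)cc(C)cc2O)c2c(O)cc(OC)cc2C1=O | target

**Totals**

Total step count: 14. Longest linear sequence: 12 steps (steps 1–6, 8, 9, 11–14).

**Steps most likely to fail**

Step 13 (proposed new method). What may go wrong: deprotonation may occur reversibly at the positions flanked by acetal and methoxy oxygens or at the benzylic methyl groups faster than at C7a, so that base is consumed without ring closure. The amide base may also add to the amide or ester carbonyl on warming. The fallback sets out from 21 and comes back at 24, and closes the same bond with inverted polarity by known chemistry. Treatment of 21 with Tf2O and 2,6-di-tert-butyl-4-methylpyridine in CH2Cl2 at −78 → 0 °C should convert the tertiary amide into the O-triflyl iminium triflate of 21 F1, a Vilsmeier–Haack-type electrophile. Intramolecular Friedel–Crafts attack by C7a, the only ring carbon that can reach C1, would give the cyclic 1-indenylidene diethyliminium triflate F2, which aqueous NaHCO3 hydrolyses to 24. This is the known triflic-anhydride amide activation followed by intramolecular Friedel–Crafts acylation. It is not the first choice because C7a is meta to both ring oxygens; high dilution and low temperature would be needed to keep the electrophile away from the more electron-rich positions of other molecules.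

Step 11. What may go wrong: transmetalation and reductive elimination at the crowded C4 position, flanked by ring B on C3 and the peri C5–H, may be slow, so that protodezincation of 18 and S–O cleavage of the triflate back to 13 take over. The fallback inverts the order of the two arylations. It sets out from 11 (with 16 and 9) and comes back at 19, bypassing steps 6–9. Triflation of 11 (Tf2O, Et3N, CH2Cl2) should give 7-methoxy-2-oxo-2H-chromen-4-yl trifluoromethanesulfonate F3. Negishi coupling of F3 with 18 under the conditions of step 11, now without a C3 substituent, would give 4-[2,6-bis(methoxymethoxy)-4-methylphenyl]-7-methoxy-2H-chromen-2-one F4. Zincation of its C3–H with TMPZnCl·LiCl (TMP = 2,2,6,6-tetramethylpiperidide) in THF at rt would give the coumarin-3-ylzinc chloride F5 (not isolated). Negishi coupling of F5 with bromide 9 (Pd2(dba)3, SPhos, THF, 60 °C) then forms the C3–ring B bond and gives 19.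

Step 3. What may go wrong: the salicylaldehyde-type phenoxide of 5 may chelate and sequester copper so that catalysis stalls, or copper may insert into the C–Br bond of 5 and give oligomeric ethers. The fallback is a metal-free nucleophilic aromatic substitution. It sets out from 5 and comes back at 6. Commercial 3-fluoro-5-methylphenol is converted (NaH, MOMCl, DMF) into 1-fluoro-3-(methoxymethoxy)-5-methylbenzene F6. Lithiation between F and OMOM (n-BuLi, THF, −78 °C) gives [2-fluoro-6-(methoxymethoxy)-4-methylphenyl]lithium F7 (not isolated), and quenching with ClCO2Me gives methyl 2-fluoro-6-(methoxymethoxy)-4-methylbenzoate F8. Heating F8 with 5 and Cs2CO3 in DMSO at 120 °C should displace the fluoride ortho to the ester and give 6; no transition metal is present, so the bromide of 5 cannot react.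

Further compounds
F1 | step 13 | O-triflyl iminium triflate of 21 (N,N-diethyl-1-{[(trifluoromethyl)sulfonyl]oxy}alk-2-en-1-iminium trifluoromethanesulfonate, geometry as in 21) | CC[N+](CC)=C(OS(=O)(=O)C(F)(F)F)/C(c1cc(OC)cc(OCOC)c1Oc1cc(C)cc(OCOC)c1C(=O)OC)=C(/c1c(OCOC)cc(C)cc1OCOC)c1ccc(OC)cc1OCOC.[O-]S(=O)(=O)C(F)(F)F
F2 | step 13 | 1-indenylidene diethyliminium triflate corresponding to 24 | CC[N+](CC)=C1C(c2cc(OC)cc(OCOC)c2Oc2cc(C)cc(OCOC)c2C(=O)OC)=C(c2c(OCOC)cc(C)cc2OCOC)c2c(OCOC)cc(OC)cc21.[O-]S(=O)(=O)C(F)(F)F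
F3 | step 11 | 7-methoxy-2-oxo-2H-chromen-4-yl trifluoromethanesulfonate | COc1ccc2c(OS(=O)(=O)C(F)(F)F)cc(=O)oc2c1
F4 | step 11 | 4-[2,6-bis(methoxymethoxy)-4-methylphenyl]-7-methoxy-2H-chromen-2-one | COCOc1cc(C)cc(OCOC)c1-c1cc(=O)oc2cc(OC)ccc12
F5 | step 11 | {4-[2,6-bis(methoxymethoxy)-4-methylphenyl]-7-methoxy-2-oxo-2H-chromen-3-yl}zinc chloride | COCOc1cc(C)cc(OCOC)c1-c1c([Zn]Cl)c(=O)oc2cc(OC)ccc12
F6 | step 3 | 1-fluoro-3-(methoxymethoxy)-5-methylbenzene | COCOc1cc(C)cc(F)c1
F7 | step 3 | [2-fluoro-6-(methoxymethoxy)-4-methylphenyl]lithium | [Li]c1c(F)cc(C)cc1OCOC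
F8 | step 3 | methyl 2-fluoro-6-(methoxymethoxy)-4-methylbenzoate | COC(=O)c1c(F)cc(C)cc1OCOC
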